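**Retrosynthetic overview**

1. The target is 8α,15-dihydroxy-14-oxolabd-13(16)-en-19-oic acid (labdane numbering). The C11–C12 bond is cut to a primary C11 radical on the decalin and a 2-acylallyl sulfone that carries C12–C16. Radical addition at C12 followed by loss of PhSO2• should make C11–C12 and the C13=C16 methylene in the same event.
2. Enabling feature: the tertiary oxygen on C8 of ring B stands 1,3 to C11 (O–C8–C9–C11). O8 and C11 can therefore be tied through one carbon into a five-membered 2-oxytetrahydrofuran (γ-lactol) ring fused on the C8–C9 bond. Its anomeric alkoxyl radical breaks the C11–C(acetal) bond, frees the C11 radical and leaves the bridge carbon on O8 as a formate, i.e. the protected 8α-ol.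
3. The lactol ring is made from trans-communic acid, which supplies rings A/B with C4 (axial CO2H), C5, C9 and C10. The sequence is side-chain ozonolysis/Pinnick oxidation to the C12 acid, Markovnikov hydration of C8=C17 (sets C8) with lactonisation, DIBAL-H reduction, and O-acetalisation with N-hydroxyphthalimide.
4. The acceptor comes from (tert-butyldimethylsilyloxy)acetaldehyde and isopropenylmagnesium bromide by oxidation and iodosulfonylation–dehydroiodination.
5. Ring order: the decalin A/B is bought intact; the only ring formed is the temporary O-ring (γ-lactone, step 2), which the key step opens again; the last step removes formate and silyl ether.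

Key step: step 8

Remark: labdane numbering is used throughout (C19 = the axial 4β-carboxyl), and trans-communic acid is taken as a purchasable chiral-pool resin acid that already has the required configuration at C4, C5, C9 and C10.

**Step 1**
Reactants: 1 trans-communic acid (labda-8(17),12E,14-trien-19-oic acid)
Product: 3 13,14,15,16-tetranorlabd-8(17)-ene-12,19-dioic acid, via 12-oxo aldehyde 2 (not isolated)
Conditions: O3 (1.0 equiv, titrated CH2Cl2 solution), CH2Cl2, −78 °C; Me2S; then NaClO2, NaH2PO4, 2-methyl-2-butene, t-BuOH/H2O, rt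
Reagents that add atoms: ozone [O-][O+]=O; sodium chlorite [Na+].[O-]Cl=O
Why: Ozonolysis then Pinnick oxidation: ozone should be consumed first by the electron-rich trisubstituted C12=C13 bond of the diene, so one equivalent leaves the hindered 1,1-disubstituted C8=C17 bond intact, and chlorite then oxidises only the aldehyde (2-methyl-2-butene scavenges HOCl); no stereocentre is touched.

**Step 2**
Reactants: 3 13,14,15,16-tetranorlabd-8(17)-ene-12,19-dioic acid
Product: 5 8α,12-epoxy-12-oxo-13,14,15,16-tetranorlabdan-19-oic acid (trans-fused γ-lactone; the 19-carboxy analogue of sclareolide), via hydroxy diacid 4 (not isolated)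
Conditions: Co(acac)2 (cat.), PhSiH3, O2 (1 atm), THF, rt; then p-TsOH (cat.), CH2Cl2, rt
Reagents that add atoms: dioxygen O=O
Why: Mukaiyama (hydrogen-atom-transfer) hydration: Markovnikov H-atom transfer gives the tertiary C8 radical, which O2 should trap on the α face, away from the axial C10 methyl, so the hydroxyl ends 8α (equatorial) and C17 8β, and acid then closes the trans-fused γ-lactone with the C12 acid without touching C8.

**Step 3**
Reactants: 5 8α,12-epoxy-12-oxo-13,14,15,16-tetranorlabdan-19-oic acid
Product: 6 8α,12-epoxy-12-hydroxy-13,14,15,16-tetranorlabdan-19-oic acid (γ-lactol, both C12 anomers)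
Conditions: DIBAL-H (3 equiv), CH2Cl2/THF, −78 °C; aq. Rochelle salt, then citric acid
Reagents that add atoms: none
Why: Partial reduction of a γ-lactone with DIBAL-H at −78 °C stops at the aluminium hemiacetal, while the first equivalent turns the hindered axial C19 acid into an unreactive aluminium carboxylate; the new C12 centre forms as an irrelevant anomer mixture.

**Step 4**
Reactants: 6 8α,12-epoxy-12-hydroxy-13,14,15,16-tetranorlabdan-19-oic acid
Product: 7 8α,12-epoxy-12-(phthalimidooxy)-13,14,15,16-tetranorlabdan-19-oic acid (anomer mixture)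
Conditions: N-hydroxyphthalimide (1.5 equiv), PPTS (cat.), 4 Å MS, CH2Cl2, rt
Reagents that add atoms: N-hydroxyphthalimide O=C1c2ccccc2C(=O)N1O
Why: Acid-catalysed acetal exchange (as in tetrahydropyranyl-ether formation or O-glycosylation of N-hydroxyphthalimide): the cyclic oxocarbenium ion at C12 is captured by the N–OH oxygen, the free acid is inert and the anomer ratio does not matter.

**Step 5**
Reactants: 8 (tert-butyldimethylsilyloxy)acetaldehyde; 9 isopropenylmagnesium bromide
Product: 10 1-[(tert-butyldimethylsilyl)oxy]-3-methylbut-3-en-2-ol (racemic)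
Conditions: THF, −78 → 0 °C; aq. NH4Cl
Reagents that add atoms: none
Why: Grignard 1,2-addition to the aldehyde; the carbinol centre is racemic and is removed in step 6.

**Step 6**
Reactants: 10 1-[(tert-butyldimethylsilyl)oxy]-3-methylbut-3-en-2-ol
Product: 11 1-[(tert-butyldimethylsilyl)oxy]-3-methylbut-3-en-2-one
Conditions: Dess–Martin periodinane, CH2Cl2, 0 °C → rt
Reagents that add atoms: none
Why: Dess–Martin oxidation of the secondary allylic alcohol to the enone under near-neutral conditions that leave the silyl ether alone.

**Step 7**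
Reactants: 11 1-[(tert-butyldimethylsilyl)oxy]-3-methylbut-3-en-2-one
Product: 13 1-[(tert-butyldimethylsilyl)oxy]-3-[(phenylsulfonyl)methyl]but-3-en-2-one, via iodo sulfone 12 (not isolated)
Conditions: PhSO2Na, I2, CH2Cl2/H2O, rt; then Et3N, CH2Cl2, 0 °C → rt
Reagents that add atoms: sodium benzenesulfinate [Na+].[O-]S(=O)c1ccccc1
Why: Iodosulfonylation–dehydroiodination: benzenesulfonyl iodide formed in the flask adds by a radical chain (PhSO2• to the terminal CH2, iodine to the tertiary α-carbon), and triethylamine should eliminate HI toward the methyl group to give the 2-acylallyl sulfone, the isomer favoured over the doubly activated vinyl sulfone.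

**Step 8**
Reactants: 7 8α,12-epoxy-12-(phthalimidooxy)-13,14,15,16-tetranorlabdan-19-oic acid; 13 1-[(tert-butyldimethylsilyl)oxy]-3-[(phenylsulfonyl)methyl]but-3-en-2-one
Product: 16 8α-formyloxy-15-[(tert-butyldimethylsilyl)oxy]-14-oxolabd-13(16)-en-19-oic acid, via alkoxyl radical 14 (not isolated), via C11 radical 15 (not isolated)
Conditions: fac-Ir(ppy)3 (1 mol %), Hantzsch ester (1.5 equiv), 13 (2.5 equiv), degassed 1,4-dioxane, blue LEDs, rt
Reagents that add atoms: none
Why: Single-electron reduction of the phthalimide of 7 by the photoexcited iridium catalyst (turned over by Hantzsch ester) cleaves the N–O bond to the anomeric alkoxyl radical 14, whose β-scission of the C11–C12 bond, driven by formation of the formate C=O, gives the primary C11 radical 15; this adds to the unsubstituted CH2 terminus of the electron-poor allyl sulfone 13, and the tertiary α-keto radical expels PhSO2• (reduced by Hantzsch ester), so that C11–C12 and C13=C16 arise together. The closest known reaction type is the anomeric alkoxyl-radical fragmentation of N-phthalimido lactol acetals with intermolecular allylation, together with the photoredox β-scission/allylation of N-alkoxyphthalimides with allyl sulfones under Hantzsch ester conditions. No ring is closed: the temporary tetrahydrofuran ring is opened by C–C β-scission, its bridge carbon stays on O8 as the formate, and the native C12 of the starting diterpene is thereby exchanged for the whole C12–C16 unit. No new stereocentre is formed; C4, C5, C8, C9 and C10 are untouched because the radical site C11 is exocyclic, and the mixed C12 acetal centre is destroyed. The step needs β-scission of C11–C12 to outrun hydrogen transfer to the alkoxyl radical, which the α-oxygen (an ester is formed) should secure. It also needs addition to outrun hydrogen abstraction by the C11 radical from Hantzsch ester, which the polarity match between the nucleophilic primary radical and the acyl-activated alkene, and the excess of 13, should secure.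

**Step 9**
Reactants: 16 8α-formyloxy-15-[(tert-butyldimethylsilyl)oxy]-14-oxolabd-13(16)-en-19-oic acid
Product: 18 8α,15-dihydroxy-14-oxolabd-13(16)-en-19-oic acid (target), via silyl ether 17 (not isolated)
Conditions: K2CO3, THF/H2O, 0 °C; then 48% aq. HF, MeCN, 0 °C → rt
Reagents that add atoms: none
Why: Saponification of the unhindered formate by acyl–oxygen cleavage (C8 configuration retained) in aqueous carbonate, where water addition to the enone is reversible, followed by fluoride cleavage of the silyl ether under acidic conditions that also protonate the carboxylate.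

**Compound list**

1 | trans-communic acid (labda-8(17),12E,14-trien-19-oic acid) | C=C/C(C)=C/C[C@@H]1[C@@]2(C)CCC[C@](C)(C(=O)O)[C@@H]2CCC1=C | starting material
2 | 12-oxo-13,14,15,16-tetranorlabd-8(17)-en-19-oic acid | O=CC[C@@H]1[C@@]2(C)CCC[C@](C)(C(=O)O)[C@@H]2CCC1=C | intermediate
3 | 13,14,15,16-tetranorlabd-8(17)-ene-12,19-dioic acid | OC(=O)C[C@@H]1[C@@]2(C)CCC[C@](C)(C(=O)O)[C@@H]2CCC1=C | intermediate
4 | 8α-hydroxy-13,14,15,16-tetranorlabdane-12,19-dioic acid | OC(=O)C[C@@H]1[C@@]2(C)CCC[C@](C)(C(=O)O)[C@@H]2CC[C@@]1(C)O | intermediate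
5 | 8α,12-epoxy-12-oxo-13,14,15,16-tetranorlabdan-19-oic acid (trans-fused γ-lactone, O on C8 α, C17 β) | O=C1C[C@@H]2[C@@]3(C)CCC[C@](C)(C(=O)O)[C@@H]3CC[C@@]2(C)O1 | intermediate
6 | 8α,12-epoxy-12-hydroxy-13,14,15,16-tetranorlabdan-19-oic acid (lactol, C12 anomers) | OC1C[C@@H]2[C@@]3(C)CCC[C@](C)(C(=O)O)[C@@H]3CC[C@@]2(C)O1 | intermediate
7 | 8α,12-epoxy-12-(phthalimidooxy)-13,14,15,16-tetranorlabdan-19-oic acid (C12 anomers) | O=C1c2ccccc2C(=O)N1OC1C[C@@H]2[C@@]3(C)CCC[C@](C)(C(=O)O)[C@@H]3CC[C@@]2(C)O1 | intermediate
8 | (tert-butyldimethylsilyloxy)acetaldehyde | O=CCO[Si](C)(C)C(C)(C)C | starting material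
9 | isopropenylmagnesium bromide | C=C(C)[Mg]Br | starting material
10 | 1-[(tert-butyldimethylsilyl)oxy]-3-methylbut-3-en-2-ol (racemic) | C=C(C)C(O)CO[Si](C)(C)C(C)(C)C | intermediate
11 | 1-[(tert-butyldimethylsilyl)oxy]-3-methylbut-3-en-2-one | C=C(C)C(=O)CO[Si](C)(C)C(C)(C)C | intermediate
12 | 1-[(tert-butyldimethylsilyl)oxy]-3-iodo-3-methyl-4-(phenylsulfonyl)butan-2-one (racemic) | CC(I)(CS(=O)(=O)c1ccccc1)C(=O)CO[Si](C)(C)C(C)(C)C | intermediate
13 | 1-[(tert-butyldimethylsilyl)oxy]-3-[(phenylsulfonyl)methyl]but-3-en-2-one | C=C(CS(=O)(=O)c1ccccc1)C(=O)CO[Si](C)(C)C(C)(C)C | intermediate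
14 | 12-oxyl radical of lactol 6 (anomeric alkoxyl radical) | [O]C1C[C@@H]2[C@@]3(C)CCC[C@](C)(C(=O)O)[C@@H]3CC[C@@]2(C)O1 | intermediate
15 | 8α-formyloxy-12,13,14,15,16-pentanorlabdan-19-oic acid 11-yl radical | [CH2][C@@H]1[C@@]2(C)CCC[C@](C)(C(=O)O)[C@@H]2CC[C@@]1(C)OC=O | intermediate
16 | 8α-formyloxy-15-[(tert-butyldimethylsilyl)oxy]-14-oxolabd-13(16)-en-19-oic acid | C=C(CC[C@@H]1[C@@]2(C)CCC[C@](C)(C(=O)O)[C@@H]2CC[C@@]1(C)OC=O)C(=O)CO[Si](C)(C)C(C)(C)C | intermediate
17 | 8α-hydroxy-15-[(tert-butyldimethylsilyl)oxy]-14-oxolabd-13(16)-en-19-oic acid | C=C(CC[C@@H]1[C@@]2(C)CCC[C@](C)(C(=O)O)[C@@H]2CC[C@@]1(C)O)C(=O)CO[Si](C)(C)C(C)(C)C | intermediate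
18 | 8α,15-dihydroxy-14-oxolabd-13(16)-en-19-oic acid | C=C(CC[C@@H]1[C@@]2(C)CCC[C@](C)(C(=O)O)[C@@H]2CC[C@@]1(C)O)C(=O)CO | target

**Step count and risks**

Total step count: 9. Longest linear sequence: 6 (steps 1, 2, 3, 4, 8, 9).

Steps most likely to fail:

1. Step 8. Hydrogen-atom transfer from Hantzsch ester to the C11 radical (or to the alkoxyl radical) may outrun C–C bond formation, and the excited photocatalyst may reductively erode the acceptor. The fallback removes both the hydrogen donor and the photocatalyst and runs a stannyl-radical chain. It sets out from 13, which with tributyltin hydride and AIBN in hot benzene (SH2′ displacement of the sulfonyl group) should give 1-[(tert-butyldimethylsilyl)oxy]-3-[(tributylstannyl)methyl]but-3-en-2-one F1. Heating 7 with F1 and AIBN in benzene lets the stannyl radical attack the phthalimide and cleave N–O; the same β-scission follows, and the C11 radical adds to F1 with loss of Bu3Sn•, which carries the chain. The fallback comes back to the route at 16.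

2. Step 2. Facial selectivity in the capture of the planar C8 radical by oxygen may be poor (the 8-epimer would give the cis-lactone), and hydrogen-atom-transfer isomerisation may move the alkene into the ring. The fallback delivers the oxygen by a polar route from the open α face. It sets out from 3, which with bicarbonate-buffered mCPBA should give 8α,17-epoxy-13,14,15,16-tetranorlabdane-12,19-dioic acid F2. Lithium triethylborohydride in excess (the dicarboxylate is formed first) then opens the epoxide at the primary C17. The fallback comes back to the route at 4, which acid closes to 5 as in step 2.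

3. Step 9. The base needed for formate hydrolysis may trigger conjugate addition to, or oligomerisation of, the α-methylene ketone, or isomerisation of the α-ketol. The fallback masks the enone during deprotection. It sets out from 16, which with thiophenol and catalytic triethylamine should give the thia-Michael adduct 8α-formyloxy-15-[(tert-butyldimethylsilyl)oxy]-14-oxo-16-(phenylthio)labdan-19-oic acid F3 (C13 epimers). Carbonate hydrolysis and aqueous HF then give 8α,15-dihydroxy-14-oxo-16-(phenylthio)labdan-19-oic acid F4. One equivalent of mCPBA at −78 °C gives 8α,15-dihydroxy-14-oxo-16-(phenylsulfinyl)labdan-19-oic acid F5, whose syn-elimination on warming in toluene over NaHCO3 should restore C13=C16. The fallback comes back to the route at 18.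

**Further compounds**

F1 | step 8 | 1-[(tert-butyldimethylsilyl)oxy]-3-[(tributylstannyl)methyl]but-3-en-2-one | C=C(C[Sn](CCCC)(CCCC)CCCC)C(=O)CO[Si](C)(C)C(C)(C)C
F2 | step 2 | 8α,17-epoxy-13,14,15,16-tetranorlabdane-12,19-dioic acid | OC(=O)C[C@@H]1[C@@]2(C)CCC[C@](C)(C(=O)O)[C@@H]2CC[C@]13CO3
F3 | step 9 | 8α-formyloxy-15-[(tert-butyldimethylsilyl)oxy]-14-oxo-16-(phenylthio)labdan-19-oic acid (C13 epimers) | O=C(CO[Si](C)(C)C(C)(C)C)C(CSc1ccccc1)CC[C@@H]1[C@@]2(C)CCC[C@](C)(C(=O)O)[C@@H]2CC[C@@]1(C)OC=O
F4 | step 9 | 8α,15-dihydroxy-14-oxo-16-(phenylthio)labdan-19-oic acid (C13 epimers) | O=C(CO)C(CSc1ccccc1)CC[C@@H]1[C@@]2(C)CCC[C@](C)(C(=O)O)[C@@H]2CC[C@@]1(C)O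
F5 | step 9 | 8α,15-dihydroxy-14-oxo-16-(phenylsulfinyl)labdan-19-oic acid (diastereomer mixture) | O=C(CO)C(CS(=O)c1ccccc1)CC[C@@H]1[C@@]2(C)CCC[C@](C)(C(=O)O)[C@@H]2CC[C@@]1(C)O
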